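**Strategy.** Everything rests on disconnecting the bond between C6 of chroman ring A and the enone carbonyl carbon. The feature exploited is the 2-hydroxyl of resorcinol ring B, ortho to the enone β-carbon, which makes the (E)-2,4-dihydroxycinnamoyl unit the open form of a 7-oxygenated coumarin. In one operation the C6-lithiated, MOM-protected chroman adds to the lactone carbonyl of 7-(methoxymethoxy)coumarin, acid removes both MOM groups and collapses all adducts to one 2-arylchromenylium ion, and buffering to pH 5–6 drains its hemiketal epimers and Z-enone into the hydrogen-bonded E-chalcone. The enantiopure chroman comes from an Evans allylation, cyclodehydration and cross-metathesis.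

Key step: step 11

Remark: it is assumed that, as for other 7-hydroxy-2-arylchromenylium ions without 3- or 5-substituents, the hydration equilibrium at pH 5–6 lies on the side of the E-chalcone; compounds 1, 3, 7 and 19 are taken as commercial.

**Step 1**
Reactants: 1 5-methoxyresorcinol
Product: 2 1-methoxy-3,5-bis(methoxymethoxy)benzene
Conditions: MOMCl, iPr2NEt, CH2Cl2, 0 °C to rt
Reagents that add atoms: chloromethyl methyl ether COCCl
Why: Twofold O-alkylation (MOM acetal formation) of the phenols should give a symmetric arene whose position between the two acetal oxygens is set up for directed lithiation.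

**Step 2**
Reactants: 2 1-methoxy-3,5-bis(methoxymethoxy)benzene; 3 β-propiolactone
Product: 6 3-[4-methoxy-2,6-bis(methoxymethoxy)phenyl]propanoic acid, via aryllithium 4 (not isolated), via arylmagnesium bromide 5 (not isolated)
Conditions: n-BuLi, THF, 0 °C; MgBr2·OEt2, 0 °C; CuBr·SMe2 (10 mol%), 3, THF–Me2S, −30 to 0 °C; 1 M HCl to pH 3, 0 °C
Reagents that add atoms: none
Why: Directed ortho-metalation should occur at the carbon flanked by both MOM ethers, and after transmetalation the copper-catalysed SN2 (alkyl–oxygen) ring opening of the β-lactone by the aryl Grignard reagent should deliver the three-carbon acid in one operation.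

**Step 3**
Reactants: 6 3-[4-methoxy-2,6-bis(methoxymethoxy)phenyl]propanoic acid; 7 (S)-4-benzyloxazolidin-2-one
Product: 9 (4S)-4-benzyl-3-{3-[4-methoxy-2,6-bis(methoxymethoxy)phenyl]propanoyl}oxazolidin-2-one, via mixed pivalic anhydride 8 (not isolated)
Conditions: PivCl, Et3N, THF, −20 °C; then 7, LiCl, −20 °C to rt
Reagents that add atoms: none
Why: N-Acylation of the Evans auxiliary through mixed anhydride 8 (LiCl/Et3N variant) should attach the acid to the oxazolidinone without strong base.

**Step 4**
Reactants: 9 (4S)-4-benzyl-3-{3-[4-methoxy-2,6-bis(methoxymethoxy)phenyl]propanoyl}oxazolidin-2-one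
Product: 11 (4S)-4-benzyl-3-{(2S)-2-[[4-methoxy-2,6-bis(methoxymethoxy)phenyl]methyl]pent-4-enoyl}oxazolidin-2-one, via sodium Z-enolate 10 (not isolated)
Conditions: NaN(SiMe3)2, THF, −78 °C; allyl iodide, −78 to −45 °C
Reagents that add atoms: allyl iodide C=CCI
Why: Evans asymmetric alkylation, in which the chelated sodium Z-enolate 10 should be allylated on the face opposite the C4 benzyl group of the auxiliary, setting the new centre as (2S), the later C3 of the chroman.

**Step 5**
Reactants: 11 (4S)-4-benzyl-3-{(2S)-2-[[4-methoxy-2,6-bis(methoxymethoxy)phenyl]methyl]pent-4-enoyl}oxazolidin-2-one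
Product: 12 benzyl (2S)-2-[[4-methoxy-2,6-bis(methoxymethoxy)phenyl]methyl]pent-4-enoate
Conditions: BnOH, n-BuLi, THF, −78 to 0 °C; H2O
Reagents that add atoms: benzyl alcohol OCc1ccccc1
Why: Transesterification with lithium benzyloxide should cleave the exocyclic imide carbonyl selectively and without epimerisation of the α-stereocentre, returning the auxiliary.

**Step 6**
Reactants: 12 benzyl (2S)-2-[[4-methoxy-2,6-bis(methoxymethoxy)phenyl]methyl]pent-4-enoate
Product: 14 (3S)-3-[[4-methoxy-2,6-bis(methoxymethoxy)phenyl]methyl]-2-methylhex-5-en-2-ol, via methyl ketone 13 (not isolated)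
Conditions: MeMgBr, CeCl3, THF, −78 to 0 °C; H2O
Reagents that add atoms: methylmagnesium bromide C[Mg]Br
Why: Double Grignard addition to the ester through methyl ketone 13 should give the tertiary alcohol, CeCl3 raising carbonyl electrophilicity and suppressing enolisation so that the α-stereocentre is retained.

**Step 7**
Reactants: 14 (3S)-3-[[4-methoxy-2,6-bis(methoxymethoxy)phenyl]methyl]-2-methylhex-5-en-2-ol
Product: 16 (3S)-7-methoxy-2,2-dimethyl-3-(prop-2-enyl)chroman-5-ol, via resorcinol triol 15 (not isolated)
Conditions: p-TsOH·H2O (0.2 equiv), MeOH, 50 °C; then solvent exchange, toluene (dilute), 70 °C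
Reagents that add atoms: none
Why: Acid-catalysed acetal methanolysis should free the symmetric resorcinol 15, whose two equivalent hydroxyls make the ensuing cyclodehydration (phenol capture of the tertiary carbocation, as in terpenylresorcinol-to-benzopyran closures) regiochemically unambiguous, while the monosubstituted alkene, chosen in place of a prenyl group for this reason, should not be protonated and C3 is not involved.

**Step 8**
Reactants: 16 (3S)-7-methoxy-2,2-dimethyl-3-(prop-2-enyl)chroman-5-ol
Product: 17 (3S)-7-methoxy-5-(methoxymethoxy)-2,2-dimethyl-3-(prop-2-enyl)chroman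
Conditions: MOMCl, iPr2NEt, CH2Cl2, 0 °C to rt
Reagents that add atoms: chloromethyl methyl ether COCCl
Why: O-Alkylation of the only free phenol should install the acetal that later directs ortho-lithiation to C6 and protects the ring-A hydroxyl.

**Step 9**
Reactants: 17 (3S)-7-methoxy-5-(methoxymethoxy)-2,2-dimethyl-3-(prop-2-enyl)chroman
Product: 18 (3S)-7-methoxy-5-(methoxymethoxy)-2,2-dimethyl-3-(3-methylbut-2-enyl)chroman
Conditions: second-generation Grubbs catalyst RuCl2(=CHPh)(PCy3)(H2IMes) (5 mol%), 2-methyl-2-butene, CH2Cl2, 40 °C, sealed tube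
Reagents that add atoms: 2-methyl-2-butene CC=C(C)C
Why: Olefin cross-metathesis of the monosubstituted alkene with excess 2-methyl-2-butene should exchange the terminal CH2 for CMe2 and release propene, the trisubstituted product being inert to further metathesis and the stereocentre untouched.

**Step 10**
Reactants: 19 umbelliferone (7-hydroxy-2H-chromen-2-one)
Product: 20 7-(methoxymethoxy)-2H-chromen-2-one
Conditions: MOMCl, iPr2NEt, DMF, 0 °C to rt
Reagents that add atoms: chloromethyl methyl ether COCCl
Why: O-Alkylation (acetal protection) of the only hydroxyl should remove the acidic proton that would quench the aryllithium and the phenoxide that would deactivate the lactone in the key step.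

**Step 11**
Reactants: 18 (3S)-7-methoxy-5-(methoxymethoxy)-2,2-dimethyl-3-(3-methylbut-2-enyl)chroman; 20 7-(methoxymethoxy)-2H-chromen-2-one
Product: 26 (E)-3-(2,4-dihydroxyphenyl)-1-[(3S)-5-hydroxy-7-methoxy-2,2-dimethyl-3-(3-methylbut-2-enyl)chroman-6-yl]prop-2-en-1-one (target), via aryllithium 21 (not isolated), via lithium lactolate 22 (not isolated), via chromenylium chloride 23 (not isolated), via hemiketal 24 (not isolated), via Z-chalcone 25 (not isolated)
Conditions: 18, n-BuLi, TMEDA, THF, 0 °C; added to 20 (1.3 equiv), THF, −78 to −20 °C; 2 M HCl in MeOH, 20 °C, dark; aq. NaOAc to pH 5–6, 40 °C, dark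
Reagents that add atoms: water O
Why: The MOM and methoxy oxygens flanking C6 should direct lithiation there and not to C8 (flanked by the methoxy group and the hindered ring oxygen), and the hard, di-ortho-substituted aryllithium 21 should add once to the lactone carbonyl of 20, a Z-locked 2-hydroxycinnamoyl donor, to give lactolate 22. Methanolic HCl should then remove both MOM groups and dehydrate every form of the adduct to the single chromenylium ion 23, and at pH 5–6 water adds at C2 to give hemiketal 24 (both C2 epimers), which opens to Z-enone 25 and isomerises thermally to 26, so that the ketone oxygen comes from water and the ring oxygen of 20 becomes the 2-hydroxyl of ring B. The closest known reactions are the addition of aryl Grignard or aryllithium reagents to coumarins to give 2-arylchromenylium (flavylium) salts and the pH-driven hydration, ring opening and cis–trans isomerisation of such salts to trans-2-hydroxychalcones. No ring of the target is closed, the pyran ring of the coumarin being a temporary ring that is carried through and opened at the end. The only new stereo-element is the enone C=C, set E under thermodynamic control because 23, 24 and 25 interconvert and the planar E-chalcone, stabilised by the hydrogen bond from the ring-A 5-hydroxyl to the carbonyl, is the expected sink, while C3 of the chroman is remote and untouched. The step needs 1,2- over 1,4-addition and mono-addition, which the hard aryllithium, low temperature, inverse addition and the hindered lactolate should secure, and it needs the prenyl group and the chalcone to survive, hence brief acid at 20 °C, exclusion of light and no base.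

**Compound list**
1 | 5-methoxyresorcinol (5-methoxybenzene-1,3-diol) | COc1cc(O)cc(O)c1 | starting material
2 | 1-methoxy-3,5-bis(methoxymethoxy)benzene | COCOc1cc(OC)cc(OCOC)c1 | intermediate
3 | β-propiolactone (oxetan-2-one) | O=C1CCO1 | starting material
4 | [4-methoxy-2,6-bis(methoxymethoxy)phenyl]lithium | [Li]c1c(OCOC)cc(OC)cc1OCOC | intermediate
5 | [4-methoxy-2,6-bis(methoxymethoxy)phenyl]magnesium bromide | Br[Mg]c1c(OCOC)cc(OC)cc1OCOC | intermediate
6 | 3-[4-methoxy-2,6-bis(methoxymethoxy)phenyl]propanoic acid | COCOc1cc(OC)cc(OCOC)c1CCC(=O)O | intermediate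
7 | (S)-4-benzyloxazolidin-2-one | O=C1N[C@@H](Cc2ccccc2)CO1 | starting material
8 | 3-[4-methoxy-2,6-bis(methoxymethoxy)phenyl]propanoic pivalic anhydride | COCOc1cc(OC)cc(OCOC)c1CCC(=O)OC(=O)C(C)(C)C | intermediate
9 | (4S)-4-benzyl-3-{3-[4-methoxy-2,6-bis(methoxymethoxy)phenyl]propanoyl}oxazolidin-2-one | COCOc1cc(OC)cc(OCOC)c1CCC(=O)N1C(=O)OC[C@@H]1Cc1ccccc1 | intermediate
10 | sodium (Z)-enolate of 9 | COCOc1cc(OC)cc(OCOC)c1C/C=C(\[O-])N1C(=O)OC[C@@H]1Cc1ccccc1.[Na+] | intermediate
11 | (4S)-4-benzyl-3-{(2S)-2-[[4-methoxy-2,6-bis(methoxymethoxy)phenyl]methyl]pent-4-enoyl}oxazolidin-2-one | COCOc1cc(OC)cc(OCOC)c1C[C@H](CC=C)C(=O)N1C(=O)OC[C@@H]1Cc1ccccc1 | intermediate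
12 | benzyl (2S)-2-[[4-methoxy-2,6-bis(methoxymethoxy)phenyl]methyl]pent-4-enoate | COCOc1cc(OC)cc(OCOC)c1C[C@H](CC=C)C(=O)OCc1ccccc1 | intermediate
13 | (3S)-3-[[4-methoxy-2,6-bis(methoxymethoxy)phenyl]methyl]hex-5-en-2-one | COCOc1cc(OC)cc(OCOC)c1C[C@H](CC=C)C(C)=O | intermediate
14 | (3S)-3-[[4-methoxy-2,6-bis(methoxymethoxy)phenyl]methyl]-2-methylhex-5-en-2-ol | COCOc1cc(OC)cc(OCOC)c1C[C@H](CC=C)C(C)(C)O | intermediate
15 | 2-[(2S)-2-(2-hydroxypropan-2-yl)pent-4-enyl]-5-methoxybenzene-1,3-diol | COc1cc(O)c(C[C@H](CC=C)C(C)(C)O)c(O)c1 | intermediate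
16 | (3S)-7-methoxy-2,2-dimethyl-3-(prop-2-enyl)chroman-5-ol | COc1cc2c(c(O)c1)C[C@H](CC=C)C(C)(C)O2 | intermediate
17 | (3S)-7-methoxy-5-(methoxymethoxy)-2,2-dimethyl-3-(prop-2-enyl)chroman | COc1cc2c(c(OCOC)c1)C[C@H](CC=C)C(C)(C)O2 | intermediate
18 | (3S)-7-methoxy-5-(methoxymethoxy)-2,2-dimethyl-3-(3-methylbut-2-enyl)chroman | COc1cc2c(c(OCOC)c1)C[C@H](CC=C(C)C)C(C)(C)O2 | intermediate
19 | umbelliferone (7-hydroxy-2H-chromen-2-one) | O=c1ccc2ccc(O)cc2o1 | starting material
20 | 7-(methoxymethoxy)-2H-chromen-2-one | COCOc1ccc2ccc(=O)oc2c1 | intermediate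
21 | [(3S)-7-methoxy-5-(methoxymethoxy)-2,2-dimethyl-3-(3-methylbut-2-enyl)chroman-6-yl]lithium | COc1cc2c(c(OCOC)c1[Li])C[C@H](CC=C(C)C)C(C)(C)O2 | intermediate
22 | lithium 2-[(3S)-7-methoxy-5-(methoxymethoxy)-2,2-dimethyl-3-(3-methylbut-2-enyl)chroman-6-yl]-7-(methoxymethoxy)-2H-chromen-2-olate (both C2 epimers) | COc1cc2c(c(OCOC)c1C1([O-])C=Cc3ccc(OCOC)cc3O1)C[C@H](CC=C(C)C)C(C)(C)O2.[Li+] | intermediate
23 | 7-hydroxy-2-[(3S)-5-hydroxy-7-methoxy-2,2-dimethyl-3-(3-methylbut-2-enyl)chroman-6-yl]chromenylium chloride | COc1cc2c(c(O)c1-c1ccc3ccc(O)cc3[o+]1)C[C@H](CC=C(C)C)C(C)(C)O2.[Cl-] | intermediate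
24 | 2-[(3S)-5-hydroxy-7-methoxy-2,2-dimethyl-3-(3-methylbut-2-enyl)chroman-6-yl]-2H-chromene-2,7-diol (both C2 epimers) | COc1cc2c(c(O)c1C1(O)C=Cc3ccc(O)cc3O1)C[C@H](CC=C(C)C)C(C)(C)O2 | intermediate
25 | (Z)-3-(2,4-dihydroxyphenyl)-1-[(3S)-5-hydroxy-7-methoxy-2,2-dimethyl-3-(3-methylbut-2-enyl)chroman-6-yl]prop-2-en-1-one | COc1cc2c(c(O)c1C(=O)/C=C\c1ccc(O)cc1O)C[C@H](CC=C(C)C)C(C)(C)O2 | intermediate
26 | (E)-3-(2,4-dihydroxyphenyl)-1-[(3S)-5-hydroxy-7-methoxy-2,2-dimethyl-3-(3-methylbut-2-enyl)chroman-6-yl]prop-2-en-1-one | COc1cc2c(c(O)c1C(=O)/C=C/c1ccc(O)cc1O)C[C@H](CC=C(C)C)C(C)(C)O2 | target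

**Step count and risks**
Total steps: 11. Longest linear sequence: 10 (steps 1–9 and 11).

Steps most likely to fail:

1. Step 11. What may go wrong: conjugate addition of 21 at C4 of the coumarin or a second addition to the ring-opened enone, incomplete drainage of the chromenylium pool to the E-enone, or acid-promoted solvolysis at the trisubstituted alkene during MOM cleavage. The fallback sets out from 18 and comes back at 26. 2,4-Dihydroxybenzaldehyde would be protected (MOMCl, iPr2NEt) as 2,4-bis(methoxymethoxy)benzaldehyde F1. A Horner–Wadsworth–Emmons reaction with diethyl [2-[methoxy(methyl)amino]-2-oxoethyl]phosphonate and NaH would give the E-configured Weinreb amide (E)-3-[2,4-bis(methoxymethoxy)phenyl]-N-methoxy-N-methylprop-2-enamide F2. Aryllithium 21, made from 18 as in step 11, would add once to F2 at −78 °C to give the tris-MOM E-chalcone F3, and HCl in MeOH at 20 °C followed by the same work-up at pH 5–6 would give 26. The geometry is then fixed by the olefination and over-addition is blocked by the chelated tetrahedral intermediate.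

2. Step 7. What may go wrong: proton loss or 1,2-hydride shift at the tertiary carbocation before the phenol closes the ring, which would erode the configuration at C3 or lead to a dihydrobenzofuran, and intermolecular alkylation of the resorcinol. The fallback sets out from 15, isolated after the methanol stage, and comes back at 16. Mono-triflation (PhNTf2, K2CO3, acetone) would give 2-[(2S)-2-(2-hydroxypropan-2-yl)pent-4-enyl]-3-hydroxy-5-methoxyphenyl trifluoromethanesulfonate F4. A palladium-catalysed intramolecular C–O coupling of the tertiary alcohol (Pd(OAc)2, 2-(di-tert-butylphosphino)-1,1'-binaphthyl, Cs2CO3, toluene, 80 °C) would then close the aryl–oxygen bond instead, with no carbocation next to C3.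

3. Step 2. What may go wrong: attack of the aryl nucleophile at the lactone carbonyl (acyl–oxygen cleavage) or oligomerisation of the lactone in place of the copper-mediated alkyl–oxygen opening. The fallback sets out from 2 and comes back at 6. Aryllithium 4 would be quenched with DMF to give 4-methoxy-2,6-bis(methoxymethoxy)benzaldehyde F5. A Knoevenagel–Doebner condensation with malonic acid (pyridine, piperidine, 90 °C) would give (E)-3-[4-methoxy-2,6-bis(methoxymethoxy)phenyl]prop-2-enoic acid F6, and hydrogenation (H2, Pd/C, EtOAc) would give 6.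

**Further compounds**
F1 | step 11 | 2,4-bis(methoxymethoxy)benzaldehyde | COCOc1ccc(C=O)c(OCOC)c1
F2 | step 11 | (E)-3-[2,4-bis(methoxymethoxy)phenyl]-N-methoxy-N-methylprop-2-enamide | COCOc1ccc(/C=C/C(=O)N(C)OC)c(OCOC)c1
F3 | step 11 | (E)-3-[2,4-bis(methoxymethoxy)phenyl]-1-[(3S)-7-methoxy-5-(methoxymethoxy)-2,2-dimethyl-3-(3-methylbut-2-enyl)chroman-6-yl]prop-2-en-1-one | COc1cc2c(c(OCOC)c1C(=O)/C=C/c1ccc(OCOC)cc1OCOC)C[C@H](CC=C(C)C)C(C)(C)O2
F4 | step 7 | 2-[(2S)-2-(2-hydroxypropan-2-yl)pent-4-enyl]-3-hydroxy-5-methoxyphenyl trifluoromethanesulfonate | COc1cc(O)c(C[C@H](CC=C)C(C)(C)O)c(OS(=O)(=O)C(F)(F)F)c1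
F5 | step 2 | 4-methoxy-2,6-bis(methoxymethoxy)benzaldehyde | COCOc1cc(OC)cc(OCOC)c1C=O
F6 | step 2 | (E)-3-[4-methoxy-2,6-bis(methoxymethoxy)phenyl]prop-2-enoic acid | COCOc1cc(OC)cc(OCOC)c1/C=C/C(=O)O
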